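**Compound numbering used throughout**

1 methyl (S)-3-hydroxy-2-methylpropanoate; 2 its TBDPS ether; 3 the Weinreb amide; 4 bromomagnesium hemiaminal (not isolated); 5 the methyl ketone; 6 the dioxolane silyl ether; 7 the dioxolane alcohol; 8 the dioxolane aldehyde; 9 5-bromo-1,2,3-trimethoxybenzene; 10 the aryl Grignard reagent; 11 MgBr2 chelate of 8 (not isolated); 12 bromomagnesium alkoxide (not isolated); 13 the anti alcohol; 14 3,4,5-trimethoxybenzoyl chloride; 15 the ester ketal; 16 Tsangin C.

## Analysis of the target

Tsangin C (16) is an open-chain butan-2-one, numbered here C1 (ketone methyl), C2 (C=O), C3 (CH–CH3) and C4 (benzylic CH–O). C4 carries a 3,4,5-trimethoxyphenyl ring directly and a 3,4,5-trimethoxybenzoyl group through its oxygen, so the only rings are the two arenes. C3 (S) and C4 (R) are adjacent stereocentres. With C2–C3–C4–C(aryl) drawn as a zigzag, the C3 methyl and the C4 oxygen lie on opposite sides, so the array is an anti aldol unit. The compound is a β-acyloxy ketone and is therefore fragile: base removes the C3 proton and expels the benzoate (E1cB) to a conjugated aryl enone, C3 epimerises through the enol, and the C4–O bond is benzylic on an electron-rich ring. The difficulty is to set the anti C3/C4 relationship in one absolute sense while keeping the C2 carbonyl masked until the very end, and then to reveal it without base. The strategy rests on the fact that C4 is bonded directly to an aryl carbon. The ring can therefore arrive as a nucleophile at an aldehyde carbon C4, whose α-carbon is C3 and whose β-carbon C2, held as a dioxolane, offers an oxygen for a six-membered magnesium chelate with the aldehyde oxygen.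

## Retrosynthetic reasoning

16 to 15. The last operation only unmasks C2; no skeletal bond is cut. Keeping C2 as a dioxolane until the end means that no intermediate is a β-acyloxy or β-hydroxy ketone while bases or nucleophiles are in use. The forward step has to hydrolyse a ketal under acid mild enough to leave the benzylic ester and the C3 centre alone.

15 to 13 and 14. The ester is cut at the acyl C–O bond. This keeps the C4–O bond intact, so the C4 configuration of 13 is carried over unchanged, and the acyl part is a commercial acid chloride. Cutting at C4–O instead would demand a displacement with inversion at a benzylic centre that ionises easily.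

13 to 8 and 10. The C4–C(aryl) bond is cut. A cut at C3–C4 would be an aldol of an unsymmetrical ketone with regiochemical and stereochemical problems, and a cut at C2–C3 would leave both stereocentres to be made elsewhere. The aryl–C4 cut gives one fragment, 8, that already holds C3 in the correct configuration and a β-oxygen able to chelate, and a second fragment, 10, that is an ordinary aryl Grignard reagent. The forward reaction must add the aryl group to the aldehyde face selected by the chelate (anti to the C3 methyl), must not epimerise C3, and must not touch C2, which the ketal ensures.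

10 to 9. The C–Mg bond comes from the C–Br bond of the commercial bromide by magnesium insertion.

8 to 7 to 6. The aldehyde is an oxidation-level adjustment of primary alcohol 7, made late because 8 is configurationally labile and volatile. Alcohol 7 is released from silyl ether 6, whose bulky silyl group carries the oxygen through the carbonyl chemistry and keeps the intermediates non-volatile.

6 to 5 to 3 to 2 to 1. The dioxolane of 6 is a protected form of methyl ketone 5. The C1–C2 bond of 5 is cut to the Weinreb amide 3, which accepts one methyl nucleophile only (through 4). Amide 3 comes from ester 2, the silyl ether of the chiral-pool hydroxy ester 1. The ester carbon of 1 becomes C2, its hydroxymethyl carbon becomes C4 and its stereocentre becomes C3. The priority order of the four substituents at this centre never changes, so it stays S from 1 to 16.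

## Alternatives that were turned down

Alternative 1: The enol-ether double bond of a 2,3-dihydrofuran is cut retrosynthetically, so that one ozonolysis would deliver both the benzoate and the methyl ketone of 16. The dihydrofuran A3, (2R,3R)-3,4-dimethyl-2,5-bis(3,4,5-trimethoxyphenyl)-2,3-dihydrofuran, would arise from a formal [3+2] annulation. The rhodium carbenoid of the diazo ketone A1 (2-diazo-1-(3,4,5-trimethoxyphenyl)propan-1-one) would add to (E)-isoelemicin A2 under a chiral dirhodium tetracarboxylate such as Rh2(DOSP)4 (whichever enantiomer furnishes (2R,3R)-A3), forming C2–C3 and then O–C4. In its favour, it is by far the shortest route, uses no protecting group, carries every heavy atom of 16 in two simple components, and unveils the sensitive functionality under neutral conditions. On step economy it is clearly stronger than the chosen route. Against it: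
- A carbenoid with an α-methyl group is prone to 1,2-hydride shift to an aryl vinyl ketone.
- Cyclopropanation competes with the zwitterionic path to the dihydrofuran.
- The absolute configuration would have to come from the catalyst in a stepwise ring closure for which the sense and level of induction cannot be predicted with confidence.
- Ozone must discriminate the enol ether from two electron-rich arenes.

The chosen route is longer, but it takes its absolute configuration from the chiral pool and sets the second centre through a well-understood chelate.

Alternative 2: The C3–CH3 bond is cut. The dilithium alkoxide-enolate of ethyl (R)-3-hydroxy-3-(3,4,5-trimethoxyphenyl)propanoate A4 would be methylated with MeI to the anti ester A5, ethyl (2S,3R)-3-hydroxy-2-methyl-3-(3,4,5-trimethoxyphenyl)propanoate. The Fráter–Seebach alkylation is one of the most dependable anti-selective reactions known. On predictability of the diastereoselection it is at least as strong as the chelate-controlled addition. Its weakness for this target lies after the key step. The ester of A5 must become a methyl ketone while the C4 oxygen is protected. The benzoate cannot be in place, since it would not survive a methyl organometallic. The free β-hydroxy ketone must then be acylated with base present, exactly where E1cB elimination and retro-aldol cleavage threaten. A4 also needs a separate enantioselective step. The overall step count is similar, but the chosen route keeps C2 masked through the acylation and exposes the ketone only in the last, acidic step.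

Alternative 3: The C3–C4 bond is cut. Deprotonation of the benzylic CH2 of the allyl benzyl ether A6, 1,2,3-trimethoxy-5-({[(2R,3E)-3-methylpent-3-en-2-yl]oxy}methyl)benzene (the alkene is assumed to be E), would trigger a [2,3]-Wittig rearrangement to the homoallylic alcohol A7, (1R,2R,3Z)-2,3-dimethyl-1-(3,4,5-trimethoxyphenyl)pent-3-en-1-ol. Acylation and ozonolysis would follow. In its favour, one step makes the central bond and both stereocentres by chirality transfer. The trisubstituted alkene is a base-stable ketone surrogate that is removed under neutral conditions, which is a gentler unmasking than the acid needed for a ketal. Against it: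
- The carbanion of a benzyl ether bearing three methoxy groups is hard to generate cleanly, because ring metalation next to the methoxy groups and [1,2]-shift compete.
- The anti/syn outcome rests on a fine conformational balance in a transition state with a trisubstituted alkene.
- A6 needs its own enantioselective synthesis.
- The final cleavage discards two carbons and exposes the arenes to ozone.

The chosen route forms only one stereocentre in its key step, but does so with a simple, predictable control element.

Key step: step 8

## Route

Step 1
Reactants: 1 methyl (S)-3-hydroxy-2-methylpropanoate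
Product: 2 methyl (S)-3-[(tert-butyldiphenylsilyl)oxy]-2-methylpropanoate
Conditions: TBDPSCl, imidazole, CH2Cl2, 0 °C → rt
Reagents that add atoms: tert-butyl(chloro)diphenylsilane, CC(C)(C)[Si](Cl)(c1ccccc1)c1ccccc1
Why: Imidazole-mediated silylation of a primary alcohol; the bulky, acid-tolerant TBDPS ether is chosen to survive the Lewis acid of step 4 and to make the early intermediates non-volatile, and the stereocentre is not involved.

Step 2
Reactants: 2 methyl (S)-3-[(tert-butyldiphenylsilyl)oxy]-2-methylpropanoate
Product: 3 (S)-3-[(tert-butyldiphenylsilyl)oxy]-N-methoxy-N,2-dimethylpropanamide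
Conditions: MeNHOMe·HCl, iPrMgCl, THF, −20 → 0 °C; aq. NH4Cl
Reagents that add atoms: N,O-dimethylhydroxylamine hydrochloride, CNOC.Cl
Why: Weinreb amide formation by aminolysis of the ester with the chloromagnesium amide made in the flask; this amide is a good nucleophile but a poor base toward the hindered α-C–H at low temperature, so C3 should be retained.

Step 3
Reactants: 3 (S)-3-[(tert-butyldiphenylsilyl)oxy]-N-methoxy-N,2-dimethylpropanamide
Product: 5 (S)-4-[(tert-butyldiphenylsilyl)oxy]-3-methylbutan-2-one, via bromomagnesium hemiaminal 4 (not isolated)
Conditions: MeMgBr (Et2O solution), THF, 0 °C; aq. NH4Cl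
Reagents that add atoms: methylmagnesium bromide, C[Mg]Br
Why: Weinreb ketone synthesis; the five-membered magnesium chelate 4 persists until work-up, so only one methyl group is added and the ketone is released only after the reagent is quenched.

Step 4
Reactants: 5 (S)-4-[(tert-butyldiphenylsilyl)oxy]-3-methylbutan-2-one
Product: 6 (S)-tert-butyl[2-(2-methyl-1,3-dioxolan-2-yl)propoxy]diphenylsilane
Conditions: TMSOCH2CH2OTMS, TMSOTf (cat.), CH2Cl2, −78 → −20 °C; pyridine, then aq. NaHCO3
Reagents that add atoms: 1,2-bis(trimethylsilyloxy)ethane, C[Si](C)(C)OCCO[Si](C)(C)C
Why: Noyori ketalisation; the reaction runs at low temperature without water or free protic acid and is driven by formation of hexamethyldisiloxane, which should avoid enolisation (epimerisation at C3) and β-elimination of the silyloxy group that hot Brønsted-acid ketalisation would risk.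

Step 5
Reactants: 6 (S)-tert-butyl[2-(2-methyl-1,3-dioxolan-2-yl)propoxy]diphenylsilane
Product: 7 (S)-2-(2-methyl-1,3-dioxolan-2-yl)propan-1-ol
Conditions: TBAF, THF, 0 °C → rt; direct filtration through silica, careful concentration
Reagents that add atoms: none
Why: Fluoride-mediated desilylation, to which the ketal is inert; the small alcohol is water-soluble and somewhat volatile, hence the non-aqueous isolation.

Step 6
Reactants: 7 (S)-2-(2-methyl-1,3-dioxolan-2-yl)propan-1-ol
Product: 8 (S)-2-(2-methyl-1,3-dioxolan-2-yl)propanal
Conditions: Dess–Martin periodinane, NaHCO3, CH2Cl2, 0 °C → rt; aq. Na2S2O3/NaHCO3; dried CH2Cl2 solution used at once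
Reagents that add atoms: none
Why: Dess–Martin oxidation under bicarbonate buffer is neutral and fast, so the α-stereocentre of the aldehyde should survive; the aldehyde is not purified or stored but taken on as a dried solution in the solvent of step 8.

Step 7
Reactants: 9 5-bromo-1,2,3-trimethoxybenzene
Product: 10 3,4,5-trimethoxyphenylmagnesium bromide
Conditions: Mg turnings, I2 (cat.), Et2O, reflux; titrated solution used directly
Reagents that add atoms: magnesium, [Mg]
Why: Grignard formation by insertion of magnesium into the aryl C–Br bond; diethyl ether is used instead of THF so that no strong donor solvent competes with the substrate for magnesium in step 8.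

Step 8
Reactants: 8 (S)-2-(2-methyl-1,3-dioxolan-2-yl)propanal; 10 3,4,5-trimethoxyphenylmagnesium bromide
Product: 13 (1R,2S)-2-(2-methyl-1,3-dioxolan-2-yl)-1-(3,4,5-trimethoxyphenyl)propan-1-ol, via MgBr2 chelate 11 (not isolated), via bromomagnesium alkoxide 12 (not isolated)
Conditions: 8, MgBr2·OEt2 (excess), CH2Cl2, −78 °C; then 10 (Et2O solution) added slowly, −78 °C; sat. aq. NH4Cl
Reagents that add atoms: none
Why: MgBr2 binds the aldehyde oxygen and one dioxolane oxygen of 8 to give the six-membered chelate 11, which fixes the rotamer about the C3–C4 bond with the C3 methyl on one face of the chelate ring and the C3 hydrogen on the other. The aryl group of 10 is delivered to the carbonyl carbon from the face that carries only the C3 hydrogen, giving alkoxide 12 and, after protonation, 13. The closest known reaction type is the Cram-chelate (β-chelation) controlled addition of Grignard, cuprate or allylmetal reagents to α-methyl β-alkoxy aldehydes, which gives the anti (anti-Felkin) carbinol. No ring is closed; the chelate is only a temporary template. The new C4 centre (R, C1 in the name of 13) is controlled by the chiral-pool C3 centre (S) through this chelate, and a face analysis of the chelate of the (S)-aldehyde shows that attack anti to the methyl gives the (1R,2S) isomer. The step needs chelate over Felkin–Anh face selectivity, because the open transition state with the bulky dioxolanyl group anti to the nucleophile would give the (1S,2S) epimer; pre-complexation with excess MgBr2·OEt2 in CH2Cl2, a THF-free solution of 10, −78 °C and the unhindered, basic dioxolane oxygen are meant to secure it. It also needs chemoselectivity for the aldehyde, which the ketal provides by masking C2, and retention at C3, which the low basicity of the arylmagnesium reagent and the low temperature should ensure.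

Step 9
Reactants: 13 (1R,2S)-2-(2-methyl-1,3-dioxolan-2-yl)-1-(3,4,5-trimethoxyphenyl)propan-1-ol; 14 3,4,5-trimethoxybenzoyl chloride
Product: 15 (1R,2S)-2-(2-methyl-1,3-dioxolan-2-yl)-1-(3,4,5-trimethoxyphenyl)propyl 3,4,5-trimethoxybenzoate
Conditions: Et3N, DMAP, CH2Cl2, 0 °C → rt
Reagents that add atoms: none
Why: DMAP-catalysed acylation through the N-acylpyridinium ion; the C4–O bond is not broken, so the configuration is retained, and because C2 is still a ketal the amine base has no β-acyloxy ketone to eliminate.

Step 10
Reactants: 15 (1R,2S)-2-(2-methyl-1,3-dioxolan-2-yl)-1-(3,4,5-trimethoxyphenyl)propyl 3,4,5-trimethoxybenzoate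
Product: 16 Tsangin C, (1R,2S)-2-methyl-3-oxo-1-(3,4,5-trimethoxyphenyl)butyl 3,4,5-trimethoxybenzoate
Conditions: PPTS (cat.), acetone–H2O (10:1), 40 °C
Reagents that add atoms: water, O
Why: Acid-catalysed ketal hydrolysis, with acetone also acting as an acceptor for the diol; the weak, buffered acid should neither enolise the new ketone fast enough to epimerise C3 nor ionise the benzylic ester, and no base is present to start E1cB elimination.

## Compound list

1 | methyl (S)-3-hydroxy-2-methylpropanoate | OC[C@H](C)C(=O)OC | starting material
2 | methyl (S)-3-[(tert-butyldiphenylsilyl)oxy]-2-methylpropanoate | CC(C)(C)[Si](c1ccccc1)(c1ccccc1)OC[C@H](C)C(=O)OC | intermediate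
3 | (S)-3-[(tert-butyldiphenylsilyl)oxy]-N-methoxy-N,2-dimethylpropanamide | CC(C)(C)[Si](c1ccccc1)(c1ccccc1)OC[C@H](C)C(=O)N(C)OC | intermediate
4 | bromomagnesium (3S)-4-[(tert-butyldiphenylsilyl)oxy]-2-[methoxy(methyl)amino]-3-methylbutan-2-olate (hemiaminal carbon unassigned; not isolated) | CC(C)(C)[Si](c1ccccc1)(c1ccccc1)OC[C@H](C)C(C)(O[Mg]Br)N(C)OC | intermediate
5 | (S)-4-[(tert-butyldiphenylsilyl)oxy]-3-methylbutan-2-one | CC(C)(C)[Si](c1ccccc1)(c1ccccc1)OC[C@H](C)C(C)=O | intermediate
6 | (S)-tert-butyl[2-(2-methyl-1,3-dioxolan-2-yl)propoxy]diphenylsilane | CC(C)(C)[Si](c1ccccc1)(c1ccccc1)OC[C@H](C)C1(C)OCCO1 | intermediate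
7 | (S)-2-(2-methyl-1,3-dioxolan-2-yl)propan-1-ol | OC[C@H](C)C1(C)OCCO1 | intermediate
8 | (S)-2-(2-methyl-1,3-dioxolan-2-yl)propanal | O=C[C@H](C)C1(C)OCCO1 | intermediate
9 | 5-bromo-1,2,3-trimethoxybenzene | COc1cc(Br)cc(OC)c1OC | starting material
10 | 3,4,5-trimethoxyphenylmagnesium bromide | COc1cc([Mg]Br)cc(OC)c1OC | intermediate
11 | MgBr2 chelate of aldehyde 8, magnesium bridging the aldehyde oxygen and one dioxolane oxygen (not isolated) | O=C[C@H](C)C1(C)OCCO1.Br[Mg]Br | intermediate
12 | bromomagnesium (1R,2S)-2-(2-methyl-1,3-dioxolan-2-yl)-1-(3,4,5-trimethoxyphenyl)propan-1-olate (not isolated) | Br[Mg]O[C@@H](c1cc(OC)c(OC)c(OC)c1)[C@H](C)C1(C)OCCO1 | intermediate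
13 | (1R,2S)-2-(2-methyl-1,3-dioxolan-2-yl)-1-(3,4,5-trimethoxyphenyl)propan-1-ol | O[C@@H](c1cc(OC)c(OC)c(OC)c1)[C@H](C)C1(C)OCCO1 | intermediate
14 | 3,4,5-trimethoxybenzoyl chloride | COc1cc(C(Cl)=O)cc(OC)c1OC | starting material
15 | (1R,2S)-2-(2-methyl-1,3-dioxolan-2-yl)-1-(3,4,5-trimethoxyphenyl)propyl 3,4,5-trimethoxybenzoate | COc1cc(C(=O)O[C@@H](c2cc(OC)c(OC)c(OC)c2)[C@H](C)C2(C)OCCO2)cc(OC)c1OC | intermediate
16 | Tsangin C, (1R,2S)-2-methyl-3-oxo-1-(3,4,5-trimethoxyphenyl)butyl 3,4,5-trimethoxybenzoate | COc1cc(C(=O)O[C@@H](c2cc(OC)c(OC)c(OC)c2)[C@H](C)C(C)=O)cc(OC)c1OC | target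

## Step count and risk

Total step count: 10. Longest linear sequence: 9 steps (steps 1 to 6, then 8, 9 and 10); step 7 is a one-step side branch.

Least certain steps:

Step 8 (key step). The most likely failure is poor facial selectivity. The open Felkin–Anh pathway, favoured by the bulky quaternary dioxolanyl group, may compete if chelation is incomplete or if the Grignard reagent reacts before the chelate has formed. The ketal methyl group may also partly shield the chelate face that must be attacked. Slow epimerisation of the aldehyde at C3 is a second risk. The fallback sets out from 8 and 10 and gives up face control in the C–C bond formation. Addition in THF without the Lewis acid should give 13 together with its C4 epimer, (1S,2S)-2-(2-methyl-1,3-dioxolan-2-yl)-1-(3,4,5-trimethoxyphenyl)propan-1-ol F1. The mixture is oxidised with Dess–Martin periodinane to the single ketone (S)-2-(2-methyl-1,3-dioxolan-2-yl)-1-(3,4,5-trimethoxyphenyl)propan-1-one F2. F2 is then reduced with LiBH(s-Bu)3 in THF at −78 °C. In the Felkin–Anh transition state of F2 the dioxolanyl group stands anti to the hydride. Because hydride and aryl have exchanged roles relative to step 8, this open transition state now leads to the anti alcohol. The sequence comes back to the route at 13.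

Step 10. The ketal is flanked by a branched carbon and may hydrolyse slowly. Forcing the acid could cause loss of the benzoate by elimination toward the conjugated enone, ionisation at the benzylic C4, or epimerisation at C3 through the enol. The fallback reverses the order of the last two steps and sets out from 13. The ketal is hydrolysed (PPTS, wet acetone) while C4 still carries a free hydroxyl, a much poorer leaving group, to give (3S,4R)-4-hydroxy-3-methyl-4-(3,4,5-trimethoxyphenyl)butan-2-one F3. F3 is then acylated with 14 in pyridine at 0 °C, without stronger base, which comes back to the route at 16.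

Step 4. Ketone 5 has an enolisable stereocentre and a β-silyloxy group. Partial epimerisation through a silyl enol ether, β-elimination, or sluggish conversion of the α-branched ketone are the likely problems. The fallback sets out from 2 and bypasses the ketone. Methylenation of the ester with Cp2TiMe2 in toluene at 65 °C should give the methyl enol ether (S)-tert-butyl[(3-methoxy-2-methylbut-3-en-1-yl)oxy]diphenylsilane F4. Ethylene glycol with catalytic PPTS in CH2Cl2 at 0 °C then adds across the enol ether and closes the dioxolane with loss of methanol. The sequence comes back to the route at 6.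

Step 7. Magnesium insertion into this electron-rich aryl bromide may start poorly in diethyl ether, or the reagent may be sparingly soluble, and adding THF would undermine the chelate of step 8. The fallback sets out from 9. Bromine–lithium exchange with n-BuLi in Et2O at −78 °C gives (3,4,5-trimethoxyphenyl)lithium F5. Transmetalation with MgBr2·OEt2 then gives a THF-free solution of the same reagent, and the sequence comes back to the route at 10.

## Further compounds

F1 | step 8 | (1S,2S)-2-(2-methyl-1,3-dioxolan-2-yl)-1-(3,4,5-trimethoxyphenyl)propan-1-ol | O[C@H](c1cc(OC)c(OC)c(OC)c1)[C@H](C)C1(C)OCCO1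
F2 | step 8 | (S)-2-(2-methyl-1,3-dioxolan-2-yl)-1-(3,4,5-trimethoxyphenyl)propan-1-one | O=C(c1cc(OC)c(OC)c(OC)c1)[C@H](C)C1(C)OCCO1
F3 | step 10 | (3S,4R)-4-hydroxy-3-methyl-4-(3,4,5-trimethoxyphenyl)butan-2-one | O[C@@H](c1cc(OC)c(OC)c(OC)c1)[C@H](C)C(C)=O
F4 | step 4 | (S)-tert-butyl[(3-methoxy-2-methylbut-3-en-1-yl)oxy]diphenylsilane | CC(C)(C)[Si](c1ccccc1)(c1ccccc1)OC[C@H](C)C(=C)OC
F5 | step 7 | (3,4,5-trimethoxyphenyl)lithium | [Li]c1cc(OC)c(OC)c(OC)c1
A1 | alternative 1 | 2-diazo-1-(3,4,5-trimethoxyphenyl)propan-1-one | CC(=[N+]=[N-])C(=O)c1cc(OC)c(OC)c(OC)c1
A2 | alternative 1 | (E)-isoelemicin, 1,2,3-trimethoxy-5-[(E)-prop-1-en-1-yl]benzene | C/C=C/c1cc(OC)c(OC)c(OC)c1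
A3 | alternative 1 | (2R,3R)-3,4-dimethyl-2,5-bis(3,4,5-trimethoxyphenyl)-2,3-dihydrofuran | COc1cc(C2O[C@@H](c3cc(OC)c(OC)c(OC)c3)[C@H](C)C=2C)cc(OC)c1OC
A4 | alternative 2 | ethyl (R)-3-hydroxy-3-(3,4,5-trimethoxyphenyl)propanoate | O[C@@H](c1cc(OC)c(OC)c(OC)c1)CC(=O)OCC
A5 | alternative 2 | ethyl (2S,3R)-3-hydroxy-2-methyl-3-(3,4,5-trimethoxyphenyl)propanoate | O[C@@H](c1cc(OC)c(OC)c(OC)c1)[C@H](C)C(=O)OCC
A6 | alternative 3 | 1,2,3-trimethoxy-5-({[(2R,3E)-3-methylpent-3-en-2-yl]oxy}methyl)benzene | C/C=C(\C)[C@@H](C)OCc1cc(OC)c(OC)c(OC)c1
A7 | alternative 3 | (1R,2R,3Z)-2,3-dimethyl-1-(3,4,5-trimethoxyphenyl)pent-3-en-1-ol | O[C@@H](c1cc(OC)c(OC)c(OC)c1)[C@H](C)/C(C)=C\C
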